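**Plan**
- Retrosynthesis: the three phenols are unmasked last (MOM ethers). Ring C is then cut at C2–C3 and at O1–C8a together, giving an aryl aldehyde (ring B, C2, O1) and the enol silane of a 2-fluoroaryl methyl ketone (ring A, C4, C3). Both prenyl groups go back to aryl bromides.
- Enabling feature: the C4 ketone sits on C4a of ring A, ortho to the O1-bearing C8a, and its alpha carbon C3 is bonded to C2. One carbonyl therefore makes C3 a nucleophile and, with fluorine as a temporary group on C8a, makes C8a an SNAr electrophile, so the aldehyde C2=O1 can be stitched in between.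
- Forward: the ring A fragment (steps 1–5) and the ring B fragment (steps 6–7) are made separately, ring C is closed between them in step 8, and step 9 frees the phenols.
- Stereochemistry: C2 (S) is set by catalyst-controlled Si-face aldol addition in step 8. It is kept because the C2–O1 bond is never broken and no chalcone is passed through.

Key step: step 8

Assumption: the (R)-tryptophan-derived catalyst of step 8 is taken as the antipode that exposes the Si face of aldehyde 10 (its mirror image is used if a model aldol shows the opposite sense), and compounds 1 and 8 and the prenylstannane are taken as purchasable.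

**Step 1**
Reactants: 1 5-fluorobenzene-1,3-diol
Product: 2 1-(2-fluoro-4,6-dihydroxyphenyl)ethan-1-one
Conditions: AcOH, BF3·OEt2 (promoter), 90 °C; then H2O
Reagents that add atoms: acetic acid CC(=O)O
Why: Friedel–Crafts C-acylation of a resorcinol goes para to one hydroxyl and ortho to the other (as with orcinol), which places the acetyl group beside fluorine; the two such positions are equivalent by symmetry.

**Step 2**
Reactants: 2 1-(2-fluoro-4,6-dihydroxyphenyl)ethan-1-one
Product: 3 1-[2-fluoro-4,6-bis(methoxymethoxy)phenyl]ethan-1-one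
Conditions: NaH, MOMCl, DMF, 0 °C → rt
Reagents that add atoms: chloromethyl methyl ether COCCl
Why: Williamson-type O-alkylation of both phenoxides (the hydrogen-bonded one needs NaH) gives acetal ethers that tolerate base, Pd and fluoride and keep ring A free of phenoxide in step 8.

**Step 3**
Reactants: 3 1-[2-fluoro-4,6-bis(methoxymethoxy)phenyl]ethan-1-one
Product: 4 1-[3-bromo-2-fluoro-4,6-bis(methoxymethoxy)phenyl]ethan-1-one
Conditions: NBS, MeCN, 0 °C → rt, dark
Reagents that add atoms: N-bromosuccinimide O=C1CCC(=O)N1Br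
Why: Electrophilic aromatic bromination of a resorcinol diether takes the carbon ortho to one ether and para to the other (C3, beside the small fluorine) and not the crowded carbon between the two ethers, as 1,3-dimethoxybenzene does.

**Step 4**
Reactants: 4 1-[3-bromo-2-fluoro-4,6-bis(methoxymethoxy)phenyl]ethan-1-one
Product: 5 1-[2-fluoro-4,6-bis(methoxymethoxy)-3-(3-methylbut-2-en-1-yl)phenyl]ethan-1-one
Conditions: Pd(PPh3)4 (5 mol %), DMF, 100 °C
Reagents that add atoms: tributyl(3-methylbut-2-en-1-yl)stannane CCCC[Sn](CCCC)(CCCC)CC=C(C)C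
Why: Stille coupling, in which the allyl fragment should couple at its unsubstituted terminus after transmetalation, puts the linear prenyl group on the carbon that becomes C8.

**Step 5**
Reactants: 5 1-[2-fluoro-4,6-bis(methoxymethoxy)-3-(3-methylbut-2-en-1-yl)phenyl]ethan-1-one
Product: 7 ({1-[2-fluoro-4,6-bis(methoxymethoxy)-3-(3-methylbut-2-en-1-yl)phenyl]ethenyl}oxy)trimethylsilane, via lithium enolate 6 (not isolated)
Conditions: LiN(i-Pr)2, THF, −78 °C; then TMSCl, −78 → 0 °C; non-aqueous work-up
Reagents that add atoms: chlorotrimethylsilane C[Si](C)(C)Cl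
Why: Kinetic deprotonation of the only enolisable position and O-silylation of the lithium enolate give the enol silane needed for a Mukaiyama aldol addition.

**Step 6**
Reactants: 8 2-bromo-3-hydroxy-4-methoxybenzaldehyde
Product: 9 2-bromo-4-methoxy-3-(methoxymethoxy)benzaldehyde
Conditions: NaH, MOMCl, THF, 0 °C → rt
Reagents that add atoms: chloromethyl methyl ether COCCl
Why: O-alkylation of the phenoxide masks the 3-hydroxyl as a MOM ether that survives the Stille coupling and step 8.

**Step 7**
Reactants: 9 2-bromo-4-methoxy-3-(methoxymethoxy)benzaldehyde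
Product: 10 4-methoxy-3-(methoxymethoxy)-2-(3-methylbut-2-en-1-yl)benzaldehyde
Conditions: Pd(PPh3)4 (5 mol %), DMF, 90 °C
Reagents that add atoms: tributyl(3-methylbut-2-en-1-yl)stannane CCCC[Sn](CCCC)(CCCC)CC=C(C)C
Why: Stille coupling at the bromide activated by the ortho formyl group installs the linear prenyl group on C2' without touching the aldehyde.

**Step 8**
Reactants: 7 ({1-[2-fluoro-4,6-bis(methoxymethoxy)-3-(3-methylbut-2-en-1-yl)phenyl]ethenyl}oxy)trimethylsilane, 10 4-methoxy-3-(methoxymethoxy)-2-(3-methylbut-2-en-1-yl)benzaldehyde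
Product: 12 (2S)-5,7-bis(methoxymethoxy)-2-[4-methoxy-3-(methoxymethoxy)-2-(3-methylbut-2-en-1-yl)phenyl]-8-(3-methylbut-2-en-1-yl)-2,3-dihydro-4H-chromen-4-one, via silyl aldol 11 (not isolated)
Conditions: (R)-tryptophan-derived B-butyl-N-tosyl-1,3,2-oxazaborolidin-5-one (20 mol %), EtCN, −78 °C; then Bu4N[Ph3SiF2] (40 mol %), THF, −78 → 0 °C; AcOH quench
Reagents that add atoms: none
Why: Proposed new method: the boron Lewis acid activates aldehyde 10 for Mukaiyama aldol addition of enol silane 7 to its Si face, which forms C2–C3 and after silyl transfer leaves silyl ether 11; fluoride then frees the C2 alkoxide, which adds to the fluorine-bearing C8a ortho to the ketone and expels fluoride (addition–elimination, SNAr), forming O1–C8a and releasing the fluoride that desilylates the next molecule of 11, so that Me3SiF is the only by-product. The closest known reaction types are the oxazaborolidinone-catalysed enantioselective Mukaiyama aldol of aryl methyl ketone enol silanes with aryl aldehydes, the fluoride-catalysed etherification of activated aryl fluorides with silyl ethers, the base-mediated closure of 1-(2-fluoroaryl)-1,3-diketones to chromones, and the aldol–cyclisation pathway of 1-alkoxy-3-siloxydiene hetero-Diels–Alder reactions with aldehydes. Ring C closes as a six-membered ring by attack of O1 on C8a, formally 6-endo-trig with respect to the C4a=C8a bond that passes the charge to the C4 carbonyl in the Meisenheimer intermediate. The C2 stereocentre is set under catalyst control in the aldol stage (Si-face attack gives 2S) and is carried through with retention because the C2–O1 bond is never broken. The step needs ring closure to outrun retro-aldol cleavage and beta-elimination of the aldolate; the ortho-acyl activation of the C–F bond, the six-membered geometry and the low standing concentration of alkoxide under the fluoride relay should secure this, and the MOM ethers keep ring A free of phenoxide that would switch off the SNAr.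

**Step 9**
Reactants: 12 (2S)-5,7-bis(methoxymethoxy)-2-[4-methoxy-3-(methoxymethoxy)-2-(3-methylbut-2-en-1-yl)phenyl]-8-(3-methylbut-2-en-1-yl)-2,3-dihydro-4H-chromen-4-one
Product: 13 (2S)-5,7-dihydroxy-2-[3-hydroxy-4-methoxy-2-(3-methylbut-2-en-1-yl)phenyl]-8-(3-methylbut-2-en-1-yl)-2,3-dihydro-4H-chromen-4-one
Conditions: HCl (1.25 M in MeOH), 0 °C → rt
Reagents that add atoms: none
Why: Acid-catalysed acetal exchange with methanol (MOM cleavage) frees the three phenols under conditions in which the acid-stable flavanone stereocentre and, at room temperature, the prenyl groups should not react.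

**Compound list**
1 | 5-fluorobenzene-1,3-diol | Oc1cc(O)cc(F)c1 | starting material
2 | 1-(2-fluoro-4,6-dihydroxyphenyl)ethan-1-one | CC(=O)c1c(O)cc(O)cc1F | intermediate
3 | 1-[2-fluoro-4,6-bis(methoxymethoxy)phenyl]ethan-1-one | CC(=O)c1c(OCOC)cc(OCOC)cc1F | intermediate
4 | 1-[3-bromo-2-fluoro-4,6-bis(methoxymethoxy)phenyl]ethan-1-one | CC(=O)c1c(OCOC)cc(OCOC)c(Br)c1F | intermediate
5 | 1-[2-fluoro-4,6-bis(methoxymethoxy)-3-(3-methylbut-2-en-1-yl)phenyl]ethan-1-one | CC(=O)c1c(OCOC)cc(OCOC)c(CC=C(C)C)c1F | intermediate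
6 | lithium 1-[2-fluoro-4,6-bis(methoxymethoxy)-3-(3-methylbut-2-en-1-yl)phenyl]ethen-1-olate | [Li+].[O-]C(=C)c1c(OCOC)cc(OCOC)c(CC=C(C)C)c1F | intermediate
7 | ({1-[2-fluoro-4,6-bis(methoxymethoxy)-3-(3-methylbut-2-en-1-yl)phenyl]ethenyl}oxy)trimethylsilane | C=C(O[Si](C)(C)C)c1c(OCOC)cc(OCOC)c(CC=C(C)C)c1F | intermediate
8 | 2-bromo-3-hydroxy-4-methoxybenzaldehyde | COc1ccc(C=O)c(Br)c1O | starting material
9 | 2-bromo-4-methoxy-3-(methoxymethoxy)benzaldehyde | COCOc1c(OC)ccc(C=O)c1Br | intermediate
10 | 4-methoxy-3-(methoxymethoxy)-2-(3-methylbut-2-en-1-yl)benzaldehyde | COCOc1c(OC)ccc(C=O)c1CC=C(C)C | intermediate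
11 | (3S)-1-[2-fluoro-4,6-bis(methoxymethoxy)-3-(3-methylbut-2-en-1-yl)phenyl]-3-[4-methoxy-3-(methoxymethoxy)-2-(3-methylbut-2-en-1-yl)phenyl]-3-[(trimethylsilyl)oxy]propan-1-one | COc1ccc([C@@H](O[Si](C)(C)C)CC(=O)c2c(OCOC)cc(OCOC)c(CC=C(C)C)c2F)c(CC=C(C)C)c1OCOC | intermediate
12 | (2S)-5,7-bis(methoxymethoxy)-2-[4-methoxy-3-(methoxymethoxy)-2-(3-methylbut-2-en-1-yl)phenyl]-8-(3-methylbut-2-en-1-yl)-2,3-dihydro-4H-chromen-4-one | COc1ccc([C@@H]2CC(=O)c3c(OCOC)cc(OCOC)c(CC=C(C)C)c3O2)c(CC=C(C)C)c1OCOC | intermediate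
13 | (2S)-5,7-dihydroxy-2-[3-hydroxy-4-methoxy-2-(3-methylbut-2-en-1-yl)phenyl]-8-(3-methylbut-2-en-1-yl)-2,3-dihydro-4H-chromen-4-one | COc1ccc([C@@H]2CC(=O)c3c(O)cc(O)c(CC=C(C)C)c3O2)c(CC=C(C)C)c1O | target

Total step count: 9
Longest linear sequence: 7 steps (steps 1, 2, 3, 4, 5, 8, 9)

**Steps most likely to fail**

Step 8. Several processes can defeat it:
- retro-aldol cleavage or beta-elimination of the fluoride-liberated aldolate before it closes the ring;
- loss of enantiopurity through reversible aldol addition or base-induced opening and reclosure of ring C;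
- poor facial selectivity at the crowded ortho-prenyl aldehyde;
- an intramolecular carbonyl-ene reaction of the aldehyde under the Lewis acid.

The fallback is the established oxa-Michael route, which forms O1–C2 instead of O1–C8a; it sets out from aldehyde 10 and returns at 12. Commercial 1-(2,4,6-trihydroxyphenyl)ethan-1-one is C-prenylated (prenyl bromide, DBU, THF) to 1-[2,4,6-trihydroxy-3-(3-methylbut-2-en-1-yl)phenyl]ethan-1-one F1. MOMCl (2 equiv) with i-Pr2NEt should mask the 4-hydroxyl and the less hindered 6-hydroxyl and leave the hydrogen-bonded hydroxyl beside the prenyl group free, giving 1-[2-hydroxy-4,6-bis(methoxymethoxy)-3-(3-methylbut-2-en-1-yl)phenyl]ethan-1-one F2. Claisen–Schmidt condensation of F2 with 10 (KOH, EtOH/H2O) gives (2E)-1-[2-hydroxy-4,6-bis(methoxymethoxy)-3-(3-methylbut-2-en-1-yl)phenyl]-3-[4-methoxy-3-(methoxymethoxy)-2-(3-methylbut-2-en-1-yl)phenyl]prop-2-en-1-one F3. NaOAc in refluxing EtOH closes ring C by intramolecular oxa-Michael addition to racemic 5,7-bis(methoxymethoxy)-2-[4-methoxy-3-(methoxymethoxy)-2-(3-methylbut-2-en-1-yl)phenyl]-8-(3-methylbut-2-en-1-yl)-2,3-dihydro-4H-chromen-4-one F4. Preparative HPLC on a chiral stationary phase then separates the (2S)-enantiomer, which is 12.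

Step 4. Oxidative addition and transmetalation may be slow at the electron-rich bromide flanked by two ortho substituents, and allylic transposition during coupling would give the branched 1,1-dimethylallyl isomer. The fallback sets out from 4 and returns at 5. Stille coupling with allyltributylstannane (Pd(PPh3)4, DMF), which has no regiochemical ambiguity, gives 1-[2-fluoro-4,6-bis(methoxymethoxy)-3-(prop-2-en-1-yl)phenyl]ethan-1-one F5. Olefin cross-metathesis with 2-methylbut-2-ene (second-generation Grubbs catalyst, CH2Cl2, 40 °C) then converts the allyl into the prenyl group of 5.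

Step 3. Bromination may occur at the carbon between the two MOM ethers or at the ketone methyl group. The fallback delivers the prenyl group by a sigmatropic shift from the 4-oxygen; it sets out from 2 and returns at 5.
- The non-chelated 4-hydroxyl of 2 is alkylated with 3-chloro-3-methylbut-1-yne (K2CO3, KI, CuI cat., acetone) to 1-{2-fluoro-6-hydroxy-4-[(2-methylbut-3-yn-2-yl)oxy]phenyl}ethan-1-one F6.
- NaH and MOMCl give 1-{2-fluoro-6-(methoxymethoxy)-4-[(2-methylbut-3-yn-2-yl)oxy]phenyl}ethan-1-one F7.
- Semi-hydrogenation (H2, Pd/CaCO3 poisoned with Pb(OAc)2, quinoline) gives 1-{2-fluoro-6-(methoxymethoxy)-4-[(2-methylbut-3-en-2-yl)oxy]phenyl}ethan-1-one F8.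
- Aromatic Claisen rearrangement (PhNEt2, 150 °C) should go to the carbon beside fluorine, away from the alkoxy-flanked carbon now that the ketone is no longer chelated, giving 1-[2-fluoro-4-hydroxy-6-(methoxymethoxy)-3-(3-methylbut-2-en-1-yl)phenyl]ethan-1-one F9.
- NaH and MOMCl then give 5.

**Further compounds**
F1 | step 8 | 1-[2,4,6-trihydroxy-3-(3-methylbut-2-en-1-yl)phenyl]ethan-1-one | CC(=O)c1c(O)cc(O)c(CC=C(C)C)c1O
F2 | step 8 | 1-[2-hydroxy-4,6-bis(methoxymethoxy)-3-(3-methylbut-2-en-1-yl)phenyl]ethan-1-one | CC(=O)c1c(OCOC)cc(OCOC)c(CC=C(C)C)c1O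
F3 | step 8 | (2E)-1-[2-hydroxy-4,6-bis(methoxymethoxy)-3-(3-methylbut-2-en-1-yl)phenyl]-3-[4-methoxy-3-(methoxymethoxy)-2-(3-methylbut-2-en-1-yl)phenyl]prop-2-en-1-one | COc1ccc(/C=C/C(=O)c2c(OCOC)cc(OCOC)c(CC=C(C)C)c2O)c(CC=C(C)C)c1OCOC
F4 | step 8 | racemic 5,7-bis(methoxymethoxy)-2-[4-methoxy-3-(methoxymethoxy)-2-(3-methylbut-2-en-1-yl)phenyl]-8-(3-methylbut-2-en-1-yl)-2,3-dihydro-4H-chromen-4-one | COc1ccc(C2CC(=O)c3c(OCOC)cc(OCOC)c(CC=C(C)C)c3O2)c(CC=C(C)C)c1OCOC
F5 | step 4 | 1-[2-fluoro-4,6-bis(methoxymethoxy)-3-(prop-2-en-1-yl)phenyl]ethan-1-one | CC(=O)c1c(OCOC)cc(OCOC)c(CC=C)c1F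
F6 | step 3 | 1-{2-fluoro-6-hydroxy-4-[(2-methylbut-3-yn-2-yl)oxy]phenyl}ethan-1-one | CC(=O)c1c(O)cc(OC(C)(C)C#C)cc1F
F7 | step 3 | 1-{2-fluoro-6-(methoxymethoxy)-4-[(2-methylbut-3-yn-2-yl)oxy]phenyl}ethan-1-one | CC(=O)c1c(OCOC)cc(OC(C)(C)C#C)cc1F
F8 | step 3 | 1-{2-fluoro-6-(methoxymethoxy)-4-[(2-methylbut-3-en-2-yl)oxy]phenyl}ethan-1-one | CC(=O)c1c(OCOC)cc(OC(C)(C)C=C)cc1F
F9 | step 3 | 1-[2-fluoro-4-hydroxy-6-(methoxymethoxy)-3-(3-methylbut-2-en-1-yl)phenyl]ethan-1-one | CC(=O)c1c(OCOC)cc(O)c(CC=C(C)C)c1F
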